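The flavone is cut at C4, a single ketone carbon bonded only to C4a of the fully substituted ring A and to C3, which carries a methoxy group; C4 can therefore be brought in as carbon monoxide. A palladium-catalysed carbonylative ketone arylation joins three components in one operation, forming the C4a–C4 and C4–C3 bonds and delivering the whole 1,3-diketone skeleton. Its precursors are a symmetric pentaoxygenated aryl iodide, with iodine on the only oxygen-free carbon of ring A between two MOM ethers, and a benzyl-protected ring B methoxymethyl ketone. Selective MOM removal then lets only the ring A phenols close ring C, and hydrogenolysis completes the target.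

Key step: step 9

Assumption: N,2-dimethoxy-N-methylacetamide (12) is taken as a purchasable reagent. The target is achiral, so no stereocentre has to be set; 14, 19 and 20 are racemic.

Step 1
Reactants: 1 2,6-dimethoxyphenol (syringol)
Product: 2 2-(benzyloxy)-1,3-dimethoxybenzene
Conditions: BnBr, K2CO3, DMF, 60 °C
Reagents that add atoms: benzyl bromide, BrCc1ccccc1
Why: The phenol is the only nucleophilic site and should be O-benzylated under carbonate in a Williamson ether synthesis.

Step 2
Reactants: 2 2-(benzyloxy)-1,3-dimethoxybenzene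
Product: 3 3-(benzyloxy)-1,5-dibromo-2,4-dimethoxybenzene
Conditions: NBS (2.1 equiv), MeCN, 0 °C to rt, dark
Reagents that add atoms: N-bromosuccinimide, O=C1CCC(=O)N1Br
Why: Electrophilic aromatic bromination of a 1,2,3-trialkoxybenzene should go to the two carbons that are ortho to one methoxy group and para to the other, since the twisted central benzyloxy group activates its para carbon only weakly; the acid-free medium spares the benzyl ether.

Step 3
Reactants: 3 3-(benzyloxy)-1,5-dibromo-2,4-dimethoxybenzene
Product: 5 5-(benzyloxy)-4,6-dimethoxybenzene-1,3-diol, via arene bis(pinacolboronate) 4 (not isolated)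
Conditions: B2pin2 (2.5 equiv), PdCl2(dppf) (5 mol%), KOAc, 1,4-dioxane, 90 °C; then THF, NaOH (aq), 30% H2O2, 0 °C; HCl (aq) to pH 5
Reagents that add atoms: hydrogen peroxide, OO (the two phenol oxygens); bis(pinacolato)diboron, CC1(C)OB(OC1(C)C)B1OC(C)(C)C(C)(C)O1 (boron of 4 only)
Why: Miyaura borylation should exchange both bromides, each with only one ortho substituent, for pinacol boronates, and alkaline peroxide then turns each C–B bond into C–O at the same carbon (boronate oxidation), all under conditions that aryl ethers tolerate.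

Step 4
Reactants: 5 5-(benzyloxy)-4,6-dimethoxybenzene-1,3-diol
Product: 6 3-(benzyloxy)-2,4-dimethoxy-1,5-bis(methoxymethoxy)benzene
Conditions: MOMCl, iPr2NEt, CH2Cl2, 0 °C to rt
Reagents that add atoms: chloromethyl methyl ether, COCCl
Why: O-alkylation of both phenols with the reactive chloromethyl ether (Williamson-type acetal formation) should give base-stable, acid-labile ethers that direct metalation and can later be removed without touching the benzyl ethers.

Step 5
Reactants: 6 3-(benzyloxy)-2,4-dimethoxy-1,5-bis(methoxymethoxy)benzene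
Product: 8 3-(benzyloxy)-6-iodo-2,4-dimethoxy-1,5-bis(methoxymethoxy)benzene, via ring A aryllithium 7 (not isolated)
Conditions: n-BuLi (1.2 equiv), THF, −20 to 0 °C; then I2, −78 °C to rt
Reagents that add atoms: iodine, II; n-butyllithium, [Li]CCCC (lithium of 7 only)
Why: Directed ortho-metalation should occur at the only ring hydrogen, which lies between two cooperatively directing MOM ethers, and iodine traps the aryllithium, so the position of iodine is unambiguous.

Step 6
Reactants: 9 2-methoxyhydroquinone
Product: 10 1,4-bis(benzyloxy)-2-methoxybenzene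
Conditions: BnBr, K2CO3, DMF, 60 °C, under N2
Reagents that add atoms: benzyl bromide, BrCc1ccccc1
Why: Double Williamson etherification of the two phenols; exclusion of air guards the hydroquinone against oxidation before it is capped.

Step 7
Reactants: 10 1,4-bis(benzyloxy)-2-methoxybenzene
Product: 11 1,4-bis(benzyloxy)-2-bromo-5-methoxybenzene
Conditions: NBS (1.05 equiv), MeCN, 0 °C
Reagents that add atoms: N-bromosuccinimide, O=C1CCC(=O)N1Br
Why: Electrophilic aromatic bromination of a 1,2,4-trialkoxybenzene should take place para to the methoxy group and ortho to a benzyloxy group, the most activated unhindered carbon, as 1,2,4-trimethoxybenzene does.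

Step 8
Reactants: 11 1,4-bis(benzyloxy)-2-bromo-5-methoxybenzene; 12 N,2-dimethoxy-N-methylacetamide
Product: 15 1-[2,5-bis(benzyloxy)-4-methoxyphenyl]-2-methoxyethan-1-one, via ring B aryllithium 13 (not isolated), via lithium hemiaminal alkoxide 14 (not isolated)
Conditions: n-BuLi (1.05 equiv), THF, −78 °C; then 12, −78 to 0 °C; 1 M HCl, 0 °C
Reagents that add atoms: n-butyllithium, [Li]CCCC (lithium of 13 and 14 only)
Why: Bromine–lithium exchange at −78 °C outruns any deprotonation, and acylation of the aryllithium by the N-methoxy-N-methylamide (Weinreb ketone synthesis) stops at the chelated adduct 14 until the quench; this fixes the acyl position through the bromide and avoids a Lewis-acid acylation with methoxyacetyl chloride, which is prone to decarbonylation and to benzyl ether loss.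

Step 9
Reactants: 8 3-(benzyloxy)-6-iodo-2,4-dimethoxy-1,5-bis(methoxymethoxy)benzene; 15 1-[2,5-bis(benzyloxy)-4-methoxyphenyl]-2-methoxyethan-1-one; 16 carbon monoxide
Product: 19 1-[4-(benzyloxy)-3,5-dimethoxy-2,6-bis(methoxymethoxy)phenyl]-3-[2,5-bis(benzyloxy)-4-methoxyphenyl]-2-methoxypropane-1,3-dione (racemic, enolisable), via sodium enolate 17 (not isolated), via sodium diketonate 18 (not isolated)
Conditions: 15 (2.2 equiv, excess recovered), NaN(SiMe3)2 (2.1 equiv), THF, 0 °C; then 8 (1.0 equiv), Pd(OAc)2 (5 mol%), Xantphos (6 mol%), CO (1 atm), 1,4-dioxane, 80 °C; AcOH quench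
Reagents that add atoms: sodium bis(trimethylsilyl)amide, [Na+].C[Si](C)(C)[N-][Si](C)(C)C (sodium of 17 and 18 only)
Why: Pd(OAc)2 is reduced in the flask to a zerovalent palladium–Xantphos complex that inserts into the C–I bond of 8; the arylpalladium iodide (divalent palladium) takes up CO to give the aroylpalladium, sodium enolate 17 displaces iodide at the metal, and reductive elimination forges C4–C3 while the CO carbon, now C4, is already bonded to C4a. The closest known reaction type is the palladium-catalysed carbonylative alpha-arylation of aryl alkyl ketones with aryl iodides to 1,3-diketones. No ring is closed, and the one new stereocentre (the methoxy-bearing carbon, future C3) is racemic and enolisable, which does not matter because it becomes sp2 in step 10. Two selectivities are needed: CO insertion must precede coupling, which the two ortho MOM ethers should secure by crowding the arylpalladium so that direct arylation is slow under 1 atm of CO, and acylation must occur at carbon, which is favoured because the C-acylated product is removed at once as the chelated sodium diketonate 18 by the second equivalent of 17. Regiochemistry on ring A needs no control, since iodine sits on the only carbon of 8 that bears no oxygen.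

Step 10
Reactants: 19 1-[4-(benzyloxy)-3,5-dimethoxy-2,6-bis(methoxymethoxy)phenyl]-3-[2,5-bis(benzyloxy)-4-methoxyphenyl]-2-methoxypropane-1,3-dione
Product: 21 7-(benzyloxy)-2-[2,5-bis(benzyloxy)-4-methoxyphenyl]-5-hydroxy-3,6,8-trimethoxy-4H-chromen-4-one, via bis-phenol diketone 20 (not isolated)
Conditions: HCl (3 M), MeOH/THF, 50 °C
Reagents that add atoms: none
Why: Acid-catalysed methanolysis of the two MOM acetals frees the ring A phenols while benzyl and methyl ethers persist, and either of the two equivalent phenols should add to the ring B ketone and lose water (cyclodehydration of an ortho-hydroxyaryl 1,3-diketone, the closing stage of a Baker–Venkataraman flavone synthesis), forming O1–C2 and the C2=C3 bond; the still-benzylated oxygen at C2' cannot close the isomeric chromone.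

Step 11
Reactants: 21 7-(benzyloxy)-2-[2,5-bis(benzyloxy)-4-methoxyphenyl]-5-hydroxy-3,6,8-trimethoxy-4H-chromen-4-one
Product: 22 5,7,2',5'-tetrahydroxy-3,6,8,4'-tetramethoxyflavone
Conditions: H2 (1 atm), 10% Pd/C, EtOAc/MeOH, rt; work-up under N2
Reagents that add atoms: none
Why: Catalytic hydrogenolysis should cleave the three benzyl aryl ethers while the methyl ethers and the conjugated, tetrasubstituted C2=C3 bond of the chromone remain; exclusion of air protects the ring B hydroquinone.

Compound list
1 | 2,6-dimethoxyphenol (syringol) | COc1cccc(OC)c1O | starting material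
2 | 2-(benzyloxy)-1,3-dimethoxybenzene | COc1cccc(OC)c1OCc1ccccc1 | intermediate
3 | 3-(benzyloxy)-1,5-dibromo-2,4-dimethoxybenzene | COc1c(Br)cc(Br)c(OC)c1OCc1ccccc1 | intermediate
4 | 2,2'-[5-(benzyloxy)-4,6-dimethoxy-1,3-phenylene]bis(4,4,5,5-tetramethyl-1,3,2-dioxaborolane) | COc1c(B2OC(C)(C)C(C)(C)O2)cc(B2OC(C)(C)C(C)(C)O2)c(OC)c1OCc1ccccc1 | intermediate
5 | 5-(benzyloxy)-4,6-dimethoxybenzene-1,3-diol | COc1c(O)cc(O)c(OC)c1OCc1ccccc1 | intermediate
6 | 3-(benzyloxy)-2,4-dimethoxy-1,5-bis(methoxymethoxy)benzene | COCOc1cc(OCOC)c(OC)c(OCc2ccccc2)c1OC | intermediate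
7 | [4-(benzyloxy)-3,5-dimethoxy-2,6-bis(methoxymethoxy)phenyl]lithium | COCOc1c([Li])c(OCOC)c(OC)c(OCc2ccccc2)c1OC | intermediate
8 | 3-(benzyloxy)-6-iodo-2,4-dimethoxy-1,5-bis(methoxymethoxy)benzene | COCOc1c(I)c(OCOC)c(OC)c(OCc2ccccc2)c1OC | intermediate
9 | 2-methoxyhydroquinone (2-methoxybenzene-1,4-diol) | COc1cc(O)ccc1O | starting material
10 | 1,4-bis(benzyloxy)-2-methoxybenzene | COc1cc(OCc2ccccc2)ccc1OCc1ccccc1 | intermediate
11 | 1,4-bis(benzyloxy)-2-bromo-5-methoxybenzene | COc1cc(OCc2ccccc2)c(Br)cc1OCc1ccccc1 | intermediate
12 | N,2-dimethoxy-N-methylacetamide | COCC(=O)N(C)OC | starting material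
13 | [2,5-bis(benzyloxy)-4-methoxyphenyl]lithium | COc1cc(OCc2ccccc2)c([Li])cc1OCc1ccccc1 | intermediate
14 | lithium 1-[2,5-bis(benzyloxy)-4-methoxyphenyl]-2-methoxy-1-[methoxy(methyl)amino]ethan-1-olate (racemic) | COCC(O[Li])(N(C)OC)c1cc(OCc2ccccc2)c(OC)cc1OCc1ccccc1 | intermediate
15 | 1-[2,5-bis(benzyloxy)-4-methoxyphenyl]-2-methoxyethan-1-one | COCC(=O)c1cc(OCc2ccccc2)c(OC)cc1OCc1ccccc1 | intermediate
16 | carbon monoxide | [C-]#[O+] | starting material
17 | sodium 1-[2,5-bis(benzyloxy)-4-methoxyphenyl]-2-methoxyethen-1-olate (double-bond geometry not assigned) | [Na+].COC=C([O-])c1cc(OCc2ccccc2)c(OC)cc1OCc1ccccc1 | intermediate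
18 | sodium enolate of 19 (delocalised diketonate, one resonance form drawn) | [Na+].COCOc1c(C(=O)C(OC)=C([O-])c2cc(OCc3ccccc3)c(OC)cc2OCc2ccccc2)c(OCOC)c(OC)c(OCc2ccccc2)c1OC | intermediate
19 | 1-[4-(benzyloxy)-3,5-dimethoxy-2,6-bis(methoxymethoxy)phenyl]-3-[2,5-bis(benzyloxy)-4-methoxyphenyl]-2-methoxypropane-1,3-dione (racemic, enolisable) | COCOc1c(C(=O)C(OC)C(=O)c2cc(OCc3ccccc3)c(OC)cc2OCc2ccccc2)c(OCOC)c(OC)c(OCc2ccccc2)c1OC | intermediate
20 | 1-[4-(benzyloxy)-2,6-dihydroxy-3,5-dimethoxyphenyl]-3-[2,5-bis(benzyloxy)-4-methoxyphenyl]-2-methoxypropane-1,3-dione (racemic) | COc1c(O)c(C(=O)C(OC)C(=O)c2cc(OCc3ccccc3)c(OC)cc2OCc2ccccc2)c(O)c(OC)c1OCc1ccccc1 | intermediate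
21 | 7-(benzyloxy)-2-[2,5-bis(benzyloxy)-4-methoxyphenyl]-5-hydroxy-3,6,8-trimethoxy-4H-chromen-4-one | COc1c(-c2cc(OCc3ccccc3)c(OC)cc2OCc2ccccc2)oc2c(OC)c(OCc3ccccc3)c(OC)c(O)c2c1=O | intermediate
22 | 5,7,2',5'-tetrahydroxy-3,6,8,4'-tetramethoxyflavone, i.e. 2-(2,5-dihydroxy-4-methoxyphenyl)-5,7-dihydroxy-3,6,8-trimethoxy-4H-chromen-4-one | COc1cc(O)c(-c2oc3c(OC)c(O)c(OC)c(O)c3c(=O)c2OC)cc1O | target

Total step count: 11. Longest linear sequence: 8 steps (steps 1–5, then 9–11); steps 6–8 form the parallel ring B branch.

Steps most likely to fail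

Step 9. Oxidative addition and CO uptake at the doubly ortho-substituted carbon may be slow, the aroylpalladium may be captured at the enolate oxygen, or the iodide may simply be reduced. The fallback sets out from 6 and 15 and comes back to the route at 19, building the same two bonds by carbonyl addition chemistry. Compound 6 would be lithiated as in step 5 and the aryllithium 7 quenched with DMF (THF, −78 °C to rt, aqueous work-up) to give 4-(benzyloxy)-3,5-dimethoxy-2,6-bis(methoxymethoxy)benzaldehyde F1. Aldol addition of sodium enolate 17, made from 15 and NaN(SiMe3)2 as in step 9, to this aldehyde at −78 °C with an acetic acid quench should give 3-[4-(benzyloxy)-3,5-dimethoxy-2,6-bis(methoxymethoxy)phenyl]-1-[2,5-bis(benzyloxy)-4-methoxyphenyl]-3-hydroxy-2-methoxypropan-1-one F2 as a mixture of diastereomers. Oxidation of the secondary alcohol with Dess–Martin periodinane (CH2Cl2, 0 °C to rt) removes both stereocentres' relevance and gives 19.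

Step 3. The second borylation may stall, protodebromination may compete, or the electron-rich resorcinol may be over-oxidised in the peroxide stage. The fallback sets out from 3 and comes back at 5: direct palladium-catalysed hydroxylation of both C–Br bonds with hydroxide (Pd2(dba)3, tBuXPhos, KOH, 1,4-dioxane/H2O, 100 °C, then HCl to pH 5), a C–O coupling that needs neither a boron intermediate nor an oxidant. This detour makes no new compound (F0).

Step 5. Deprotonation at the benzylic CH2 of the benzyl ether followed by Wittig rearrangement may compete with ring metalation, or metalation may be incomplete. The fallback sets out from 5 and comes back at 8 by reversing the order and using electrophilic instead of anionic chemistry. Iodination of diol 5 at its single free ring carbon with N-iodosuccinimide (MeCN, 0 °C) should give 5-(benzyloxy)-2-iodo-4,6-dimethoxybenzene-1,3-diol F3, and MOMCl/iPr2NEt (CH2Cl2, 0 °C to rt) then gives 8.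

Further compounds
F1 | step 9 | 4-(benzyloxy)-3,5-dimethoxy-2,6-bis(methoxymethoxy)benzaldehyde | COCOc1c(C=O)c(OCOC)c(OC)c(OCc2ccccc2)c1OC
F2 | step 9 | 3-[4-(benzyloxy)-3,5-dimethoxy-2,6-bis(methoxymethoxy)phenyl]-1-[2,5-bis(benzyloxy)-4-methoxyphenyl]-3-hydroxy-2-methoxypropan-1-one (racemic mixture of diastereomers) | COCOc1c(C(O)C(OC)C(=O)c2cc(OCc3ccccc3)c(OC)cc2OCc2ccccc2)c(OCOC)c(OC)c(OCc2ccccc2)c1OC
F0 | step 3 | none | none
F3 | step 5 | 5-(benzyloxy)-2-iodo-4,6-dimethoxybenzene-1,3-diol | COc1c(O)c(I)c(O)c(OC)c1OCc1ccccc1
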